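**Retrosynthetic overview**
- Third and last ring: the nine-membered oxacycle (ten-membered carbocycle) by ring-closing metathesis at C4=C5, between the furanone isopropenyl group and a vinyl group on C6.
- Second ring: the α-methylene-γ-butyrolactone by lactonisation of O6 onto an acrylate ester, after O8 is capped as the methacrylate; the C6 vinyl group comes from the glyceraldehyde CH2OH (oxidation, methylenation).
- Key union: C7–C8 by indium Barbier allylation of a furanone α-acetoxy aldehyde (C1–C4, C8–C10) with a Z-2-(bromomethyl)acrylate made from D-glyceraldehyde acetonide and methyl acrylate (C5–C7, C11–C13); this sets C7 and C8.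
- First ring: the 3(2H)-furanone by gold-catalysed cyclisation of an α′-hydroxy ynone, made from a Seebach dioxolanone aldol adduct ((R)-lactic acid gives C10, the aldol with dimethoxyacetaldehyde gives C9) and 2-methylbut-1-en-3-yne.
- Ring order: furanone, then lactone, then macrocycle. Atom numbers C1–C15 are germacrane numbers of the target.

Assumption: (R)-glyceraldehyde acetonide and anhydrous 2,2-dimethoxyacetaldehyde (dried from the commercial aqueous solution) count as commercial starting materials; the route is a proposal and has not been run.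

**Step 1**
Reactants: 1 (R)-lactic acid; 2 pivalaldehyde
Product: 3 (2R,5R)-2-tert-butyl-5-methyl-1,3-dioxolan-4-one
Conditions: TsOH·H2O (cat.), H2SO4 (cat.), pentane, reflux, Dean–Stark; recrystallise from pentane/Et2O at −78 °C
Reagents that add atoms: none
Why: Reversible acid-catalysed acetalisation of the α-hydroxy acid (Seebach dioxolanone formation) favours the cis isomer, which crystallises, so the acetal centre is set under thermodynamic control relative to the lactate centre.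

**Step 2**
Reactants: 3 (2R,5R)-2-tert-butyl-5-methyl-1,3-dioxolan-4-one; 4 2,2-dimethoxyacetaldehyde
Product: 6 (2R,5S)-2-tert-butyl-5-[(1R)-1-hydroxy-2,2-dimethoxyethyl]-5-methyl-1,3-dioxolan-4-one, via lithium enolate 5 (not isolated)
Conditions: LiN(iPr)2 (LDA, 1.1 equiv), THF, −78 °C, 30 min; 4 (1.3 equiv), −78 °C; AcOH quench at −78 °C
Reagents that add atoms: LiN(iPr)2, lithium diisopropylamide, [Li+].CC(C)[N-]C(C)C (lithium of 5 only)
Why: Aldol addition of the Seebach enolate (self-regeneration of stereocentres) occurs trans to tert-butyl, giving quaternary C10 with net retention, and the Zimmerman–Traxler chair of the ring-locked enolate (methyl cis to OLi) places the new C9 hydroxyl anti to the ring oxygen, the minor C9 epimer being removed by chromatography.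

**Step 3**
Reactants: 6 (2R,5S)-2-tert-butyl-5-[(1R)-1-hydroxy-2,2-dimethoxyethyl]-5-methyl-1,3-dioxolan-4-one; 7 2-methylbut-1-en-3-yne
Product: 10 (6S,7R)-6,7-dihydroxy-8,8-dimethoxy-2,6-dimethyloct-1-en-3-yn-5-one, via lithium acetylide 8 (not isolated), via hemiketal dialkoxide 9 (not isolated)
Conditions: 7 (3.5 equiv), n-BuLi (3.2 equiv), THF, −78 °C; add 6, −78 to −40 °C; AcOH/THF quench at −78 °C, then aq. NaHCO3, rt
Reagents that add atoms: n-BuLi, butyllithium, [Li]CCCC (lithium of 8 and 9 only)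
Why: Acyl substitution of the acylal-type lactone by the acetylide stops at the tetrahedral adduct, which persists at low temperature and on protonation collapses with loss of pivalaldehyde to the α′-hydroxy ynone, with no stereocentre touched.

**Step 4**
Reactants: 10 (6S,7R)-6,7-dihydroxy-8,8-dimethoxy-2,6-dimethyloct-1-en-3-yn-5-one
Product: 11 (2R,3S)-3-hydroxy-1,1-dimethoxy-3,7-dimethyl-4-oxooct-7-en-5-yn-2-yl acetate
Conditions: Ac2O (1.5 equiv), pyridine, CH2Cl2, 0 °C
Reagents that add atoms: acetic anhydride, CC(=O)OC(C)=O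
Why: Chemoselective O-acetylation of the secondary C9 hydroxyl leaves the tertiary hydroxyl free and blocks a competing 6-endo cyclisation in the next step, with no stereocentre affected.

**Step 5**
Reactants: 11 (2R,3S)-3-hydroxy-1,1-dimethoxy-3,7-dimethyl-4-oxooct-7-en-5-yn-2-yl acetate
Product: 12 (1R)-2,2-dimethoxy-1-[(2S)-2-methyl-3-oxo-5-(prop-1-en-2-yl)-2,3-dihydrofuran-2-yl]ethyl acetate
Conditions: (4-CF3C6H4)3PAuCl (5 mol%), AgOTf (5 mol%), toluene, rt
Reagents that add atoms: none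
Why: Gold-catalysed 5-endo-dig hydroalkoxylation of the α′-hydroxy ynone closes the 3(2H)-furanone, and the tertiary carbinol carbon becomes C10 unchanged.

**Step 6**
Reactants: 12 (1R)-2,2-dimethoxy-1-[(2S)-2-methyl-3-oxo-5-(prop-1-en-2-yl)-2,3-dihydrofuran-2-yl]ethyl acetate
Product: 13 (1R)-1-[(2S)-2-methyl-3-oxo-5-(prop-1-en-2-yl)-2,3-dihydrofuran-2-yl]-2-oxoethyl acetate
Conditions: TFA/H2O (9:1), CH2Cl2, 0 °C to rt; used crude at once
Reagents that add atoms: water, O
Why: Acid-catalysed acetal hydrolysis unmasks the C8 aldehyde without base, which would open the furanone by E1cB elimination, and leaves C9 and C10 untouched.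

**Step 7**
Reactants: 14 (R)-2,2-dimethyl-1,3-dioxolane-4-carbaldehyde; 15 methyl acrylate
Product: 16 methyl 2-{[(4R)-2,2-dimethyl-1,3-dioxolan-4-yl](hydroxy)methyl}prop-2-enoate (both carbinol epimers)
Conditions: DABCO (0.5 equiv), 1,4-dioxane/H2O (1:1), rt, 3–5 d
Reagents that add atoms: none
Why: Morita–Baylis–Hillman reaction joins acrylate C-α to the aldehyde; the new carbinol centre forms as a mixture that is erased in the next step, and the dioxolane centre (C6) is kept.

**Step 8**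
Reactants: 16 methyl 2-{[(4R)-2,2-dimethyl-1,3-dioxolan-4-yl](hydroxy)methyl}prop-2-enoate
Product: 18 methyl (2Z)-2-(bromomethyl)-3-[(4S)-2,2-dimethyl-1,3-dioxolan-4-yl]prop-2-enoate, via allylic mesylate 17 (not isolated)
Conditions: Ms2O (1.3 equiv), Et3N (2 equiv), CH2Cl2, −20 °C; then LiBr (5 equiv), THF, 0 °C to rt
Reagents that add atoms: LiBr, lithium bromide, [Li+].[Br-] (bromine of 18); Ms2O, methanesulfonic anhydride, CS(=O)(=O)OS(C)(=O)=O (mesyl group of 17 only)
Why: Sulfonylation followed by SN2′ displacement with bromide (allylic transposition) gives the thermodynamically preferred trisubstituted alkene with the dioxolanyl group trans to the ester and cis to CH2Br.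

**Step 9**
Reactants: 13 (1R)-1-[(2S)-2-methyl-3-oxo-5-(prop-1-en-2-yl)-2,3-dihydrofuran-2-yl]-2-oxoethyl acetate; 18 methyl (2Z)-2-(bromomethyl)-3-[(4S)-2,2-dimethyl-1,3-dioxolan-4-yl]prop-2-enoate
Product: 20 methyl (3R,4S,5S)-5-(acetyloxy)-3-[(4S)-2,2-dimethyl-1,3-dioxolan-4-yl]-4-hydroxy-5-[(2S)-2-methyl-3-oxo-5-(prop-1-en-2-yl)-2,3-dihydrofuran-2-yl]-2-methylidenepentanoate, via allylindium dibromide 19 (not isolated)
Conditions: In powder (1.5 equiv), THF/H2O (1:1), rt, sonication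
Reagents that add atoms: indium, [In] (metal of 19 only)
Why: Indium-mediated Barbier allylation proceeds by γ-attack through a Zimmerman–Traxler chair in which the Z-configured allylindium gives the C7/C8 relationship of the target, the aldehyde approaches C7 anti to the allylic C–O bond of the dioxolane (1,2-induction from C6), and the α-acetoxy aldehyde reacts in the Cornforth/polar Felkin–Anh sense (O8 anti to O9), so all three elements converge on one diastereomer.

**Step 10**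
Reactants: 20 methyl (3R,4S,5S)-5-(acetyloxy)-3-[(4S)-2,2-dimethyl-1,3-dioxolan-4-yl]-4-hydroxy-5-[(2S)-2-methyl-3-oxo-5-(prop-1-en-2-yl)-2,3-dihydrofuran-2-yl]-2-methylidenepentanoate
Product: 21 methyl (3S,4S,5S)-5-(acetyloxy)-3-[(4S)-2,2-dimethyl-1,3-dioxolan-4-yl]-5-[(2S)-2-methyl-3-oxo-5-(prop-1-en-2-yl)-2,3-dihydrofuran-2-yl]-2-methylidene-4-[(2-methylprop-2-enoyl)oxy]pentanoate
Conditions: methacrylic anhydride (3 equiv), Et3N (4 equiv), DMAP (0.2 equiv), CH2Cl2, 0 °C to rt
Reagents that add atoms: methacrylic anhydride, C=C(C)C(=O)OC(=O)C(C)=C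
Why: DMAP-catalysed acylation of the secondary C8 alcohol outruns lactonisation onto the neighbouring ester and fixes O8 as the methacrylate with retention (the descriptor at C7 changes only by CIP priority).

**Step 11**
Reactants: 21 methyl (3S,4S,5S)-5-(acetyloxy)-3-[(4S)-2,2-dimethyl-1,3-dioxolan-4-yl]-5-[(2S)-2-methyl-3-oxo-5-(prop-1-en-2-yl)-2,3-dihydrofuran-2-yl]-2-methylidene-4-[(2-methylprop-2-enoyl)oxy]pentanoate
Product: 23 (1S,2S)-2-(acetyloxy)-1-[(2S,3S)-2-(hydroxymethyl)-4-methylidene-5-oxooxolan-3-yl]-2-[(2S)-2-methyl-3-oxo-5-(prop-1-en-2-yl)-2,3-dihydrofuran-2-yl]ethyl 2-methylprop-2-enoate, via diol ester 22 (not isolated)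
Conditions: AcOH/H2O (4:1), 40 °C; concentrate; TsOH·H2O (0.1 equiv), CH2Cl2, rt
Reagents that add atoms: none
Why: Acidic acetonide hydrolysis frees the C5/C6 diol and the secondary C6 hydroxyl closes the γ-lactone onto the acrylate ester by acid-catalysed transesterification (five-membered ring favoured over the δ-lactone), giving the trans-disubstituted α-methylene-γ-butyrolactone with all centres retained.

**Step 12**
Reactants: 23 (1S,2S)-2-(acetyloxy)-1-[(2S,3S)-2-(hydroxymethyl)-4-methylidene-5-oxooxolan-3-yl]-2-[(2S)-2-methyl-3-oxo-5-(prop-1-en-2-yl)-2,3-dihydrofuran-2-yl]ethyl 2-methylprop-2-enoate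
Product: 24 (1S,2S)-2-(acetyloxy)-1-[(2S,3R)-2-formyl-4-methylidene-5-oxooxolan-3-yl]-2-[(2S)-2-methyl-3-oxo-5-(prop-1-en-2-yl)-2,3-dihydrofuran-2-yl]ethyl 2-methylprop-2-enoate
Conditions: Dess–Martin periodinane (1.5 equiv), NaHCO3, CH2Cl2, 0 °C to rt
Reagents that add atoms: none
Why: Dess–Martin oxidation of the primary alcohol under buffered, non-basic conditions spares the adjacent C6 centre and the Michael acceptors (the C7 descriptor changes by CIP priority only).

**Step 13**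
Reactants: 24 (1S,2S)-2-(acetyloxy)-1-[(2S,3R)-2-formyl-4-methylidene-5-oxooxolan-3-yl]-2-[(2S)-2-methyl-3-oxo-5-(prop-1-en-2-yl)-2,3-dihydrofuran-2-yl]ethyl 2-methylprop-2-enoate
Product: 25 (1S,2S)-2-(acetyloxy)-1-[(2R,3S)-2-ethenyl-4-methylidene-5-oxooxolan-3-yl]-2-[(2S)-2-methyl-3-oxo-5-(prop-1-en-2-yl)-2,3-dihydrofuran-2-yl]ethyl 2-methylprop-2-enoate
Conditions: CH2I2 (5 equiv), Zn dust (9 equiv), Ti(OiPr)4 (1 equiv), THF, 0 °C to rt
Reagents that add atoms: diiodomethane, ICI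
Why: Takai-type methylenation with the gem-dizinc reagent is non-basic and aldehyde-selective, so C6 is not epimerised and the esters, ketone and acrylates are untouched.

**Step 14**
Reactants: 25 (1S,2S)-2-(acetyloxy)-1-[(2R,3S)-2-ethenyl-4-methylidene-5-oxooxolan-3-yl]-2-[(2S)-2-methyl-3-oxo-5-(prop-1-en-2-yl)-2,3-dihydrofuran-2-yl]ethyl 2-methylprop-2-enoate
Product: 26 (4Z,6R,7S,8S,9S,10S)-9-acetoxy-8-(methacryloyloxy)-1-oxo-3,10-epoxygermacra-2,4,11(13)-trien-12,6-olide (CNP0365569.2)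
Conditions: second-generation Hoveyda–Grubbs catalyst RuCl2(H2IMes)(=CH-C6H4-2-OiPr) (20 mol%, in portions), 1,4-benzoquinone (20 mol%), toluene (1 mM), 90 °C, Ar sparge
Reagents that add atoms: none
Why: Ring-closing metathesis loads the catalyst on the vinyl group and closes onto the isopropenyl group with loss of ethene, and the nine-membered oxacycle can hold the trisubstituted C4=C5 bond only in the cis-in-ring (Z) geometry of the target.

**Compound list**
1 | (R)-lactic acid | C[C@@H](O)C(=O)O | starting material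
2 | pivalaldehyde | CC(C)(C)C=O | starting material
3 | (2R,5R)-2-tert-butyl-5-methyl-1,3-dioxolan-4-one | C[C@H]1O[C@@H](C(C)(C)C)OC1=O | intermediate
4 | 2,2-dimethoxyacetaldehyde | COC(OC)C=O | starting material
5 | lithium (2R)-2-tert-butyl-5-methyl-1,3-dioxol-4-olate (lithium enolate) | CC1=C([O-])O[C@H](C(C)(C)C)O1.[Li+] | intermediate (not isolated)
6 | (2R,5S)-2-tert-butyl-5-[(1R)-1-hydroxy-2,2-dimethoxyethyl]-5-methyl-1,3-dioxolan-4-one | COC(OC)[C@H](O)[C@]1(C)O[C@@H](C(C)(C)C)OC1=O | intermediate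
7 | 2-methylbut-1-en-3-yne | C=C(C)C#C | starting material
8 | (3-methylbut-3-en-1-yn-1-yl)lithium (lithium acetylide) | [Li]C#CC(C)=C | intermediate (not isolated)
9 | dilithium (2R,5S)-2-tert-butyl-5-[(1R)-2,2-dimethoxy-1-oxidoethyl]-5-methyl-4-(3-methylbut-3-en-1-yn-1-yl)-1,3-dioxolan-4-olate (hemiketal dialkoxide, C4 undefined) | COC(OC)[C@H]([O-])[C@]1(C)O[C@@H](C(C)(C)C)OC1([O-])C#CC(C)=C.[Li+].[Li+] | intermediate (not isolated)
10 | (6S,7R)-6,7-dihydroxy-8,8-dimethoxy-2,6-dimethyloct-1-en-3-yn-5-one | C=C(C)C#CC(=O)[C@@](C)(O)[C@@H](O)C(OC)OC | intermediate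
11 | (2R,3S)-3-hydroxy-1,1-dimethoxy-3,7-dimethyl-4-oxooct-7-en-5-yn-2-yl acetate | C=C(C)C#CC(=O)[C@@](C)(O)[C@@H](OC(C)=O)C(OC)OC | intermediate
12 | (1R)-2,2-dimethoxy-1-[(2S)-2-methyl-3-oxo-5-(prop-1-en-2-yl)-2,3-dihydrofuran-2-yl]ethyl acetate | C=C(C)C1=CC(=O)[C@@](C)(O1)[C@@H](OC(C)=O)C(OC)OC | intermediate
13 | (1R)-1-[(2S)-2-methyl-3-oxo-5-(prop-1-en-2-yl)-2,3-dihydrofuran-2-yl]-2-oxoethyl acetate | C=C(C)C1=CC(=O)[C@@](C)(O1)[C@@H](OC(C)=O)C=O | intermediate
14 | (R)-2,2-dimethyl-1,3-dioxolane-4-carbaldehyde (D-glyceraldehyde acetonide) | O=C[C@H]1COC(C)(C)O1 | starting material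
15 | methyl acrylate | C=CC(=O)OC | starting material
16 | methyl 2-{[(4R)-2,2-dimethyl-1,3-dioxolan-4-yl](hydroxy)methyl}prop-2-enoate (both carbinol epimers) | C=C(C(=O)OC)C(O)[C@H]1COC(C)(C)O1 | intermediate
17 | methyl 2-{[(4R)-2,2-dimethyl-1,3-dioxolan-4-yl][(methanesulfonyl)oxy]methyl}prop-2-enoate (allylic mesylate) | C=C(C(=O)OC)C(OS(C)(=O)=O)[C@H]1COC(C)(C)O1 | intermediate (not isolated)
18 | methyl (2Z)-2-(bromomethyl)-3-[(4S)-2,2-dimethyl-1,3-dioxolan-4-yl]prop-2-enoate | COC(=O)/C(CBr)=C/[C@H]1COC(C)(C)O1 | intermediate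
19 | {(2Z)-3-[(4S)-2,2-dimethyl-1,3-dioxolan-4-yl]-2-(methoxycarbonyl)prop-2-en-1-yl}indium dibromide (allylindium dibromide) | COC(=O)/C(C[In](Br)Br)=C/[C@H]1COC(C)(C)O1 | intermediate (not isolated)
20 | methyl (3R,4S,5S)-5-(acetyloxy)-3-[(4S)-2,2-dimethyl-1,3-dioxolan-4-yl]-4-hydroxy-5-[(2S)-2-methyl-3-oxo-5-(prop-1-en-2-yl)-2,3-dihydrofuran-2-yl]-2-methylidenepentanoate | C=C(C)C1=CC(=O)[C@@](C)(O1)[C@@H](OC(C)=O)[C@@H](O)[C@@H](C(=C)C(=O)OC)[C@H]2COC(C)(C)O2 | intermediate
21 | methyl (3S,4S,5S)-5-(acetyloxy)-3-[(4S)-2,2-dimethyl-1,3-dioxolan-4-yl]-5-[(2S)-2-methyl-3-oxo-5-(prop-1-en-2-yl)-2,3-dihydrofuran-2-yl]-2-methylidene-4-[(2-methylprop-2-enoyl)oxy]pentanoate | C=C(C)C1=CC(=O)[C@@](C)(O1)[C@@H](OC(C)=O)[C@@H](OC(=O)C(C)=C)[C@@H](C(=C)C(=O)OC)[C@H]2COC(C)(C)O2 | intermediate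
22 | methyl (3S,4S,5S)-5-(acetyloxy)-3-[(1S)-1,2-dihydroxyethyl]-5-[(2S)-2-methyl-3-oxo-5-(prop-1-en-2-yl)-2,3-dihydrofuran-2-yl]-2-methylidene-4-[(2-methylprop-2-enoyl)oxy]pentanoate (diol ester) | C=C(C)C1=CC(=O)[C@@](C)(O1)[C@@H](OC(C)=O)[C@@H](OC(=O)C(C)=C)[C@@H](C(=C)C(=O)OC)[C@H](O)CO | intermediate (not isolated)
23 | (1S,2S)-2-(acetyloxy)-1-[(2S,3S)-2-(hydroxymethyl)-4-methylidene-5-oxooxolan-3-yl]-2-[(2S)-2-methyl-3-oxo-5-(prop-1-en-2-yl)-2,3-dihydrofuran-2-yl]ethyl 2-methylprop-2-enoate | C=C(C)C1=CC(=O)[C@@](C)(O1)[C@@H](OC(C)=O)[C@@H](OC(=O)C(C)=C)[C@H]2C(=C)C(=O)O[C@@H]2CO | intermediate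
24 | (1S,2S)-2-(acetyloxy)-1-[(2S,3R)-2-formyl-4-methylidene-5-oxooxolan-3-yl]-2-[(2S)-2-methyl-3-oxo-5-(prop-1-en-2-yl)-2,3-dihydrofuran-2-yl]ethyl 2-methylprop-2-enoate | C=C(C)C1=CC(=O)[C@@](C)(O1)[C@@H](OC(C)=O)[C@@H](OC(=O)C(C)=C)[C@H]2C(=C)C(=O)O[C@@H]2C=O | intermediate
25 | (1S,2S)-2-(acetyloxy)-1-[(2R,3S)-2-ethenyl-4-methylidene-5-oxooxolan-3-yl]-2-[(2S)-2-methyl-3-oxo-5-(prop-1-en-2-yl)-2,3-dihydrofuran-2-yl]ethyl 2-methylprop-2-enoate | C=C(C)C1=CC(=O)[C@@](C)(O1)[C@@H](OC(C)=O)[C@@H](OC(=O)C(C)=C)[C@H]2C(=C)C(=O)O[C@@H]2C=C | intermediate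
26 | (4Z,6R,7S,8S,9S,10S)-9-acetoxy-8-(methacryloyloxy)-1-oxo-3,10-epoxygermacra-2,4,11(13)-trien-12,6-olide (CNP0365569.2) | C=C(C)C(=O)O[C@H]1[C@H]2C(=C)C(=O)O[C@@H]2/C=C(/C)C2=CC(=O)[C@@](C)(O2)[C@H]1OC(C)=O | target

**Totals**
Total steps: 14. Longest linear sequence: 12 (steps 1–6, then 9–14); the bromide branch is steps 7–8.

**Steps most likely to fail, and fallbacks**

Step 9 is the main risk: both partners are hindered and three stereocontrol elements must cooperate in water. The fallback sets out from 18 and replaces the Barbier reaction by a catalysed allylboration. Borylation of 18 (B2pin2, Pd2(dba)3 cat., KOAc, toluene, 50 °C) gives methyl (2E)-3-[(4S)-2,2-dimethyl-1,3-dioxolan-4-yl]-2-[(4,4,5,5-tetramethyl-1,3,2-dioxaborolan-2-yl)methyl]prop-2-enoate F1 (same alkene geometry as 18; the descriptor changes by CIP priority). F1 and aldehyde 13 with Sc(OTf)3 (10 mol%) in toluene at −78 °C react through the same closed chair, and aqueous work-up before any lactonisation gives the hydroxy ester, so the fallback comes back to the route at 20.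

Step 14 is the second risk: a strained ring, a trisubstituted alkene from an electron-poor isopropenyl group, and a free exo-methylene lactone that can sequester the catalyst. The fallback sets out from 25 and masks the lactone alkene. Dimethylamine (2 M in THF, 0 °C) adds selectively to the α-methylene lactone to give (1S,2S)-2-(acetyloxy)-1-[(2R,3S)-4-[(dimethylamino)methyl]-2-ethenyl-5-oxooxolan-3-yl]-2-[(2S)-2-methyl-3-oxo-5-(prop-1-en-2-yl)-2,3-dihydrofuran-2-yl]ethyl 2-methylprop-2-enoate F2. Ring-closing metathesis of F2 as its tosylate salt, with the same catalyst, gives (4Z,6R,7S,8S,9S,10S)-9-acetoxy-13-(dimethylamino)-8-(methacryloyloxy)-1-oxo-3,10-epoxygermacra-2,4-dien-12,6-olide F3. Quaternisation with MeI in MeCN followed by aqueous NaHCO3 eliminates trimethylamine and restores the exo-methylene group, coming back to the route at 26.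

Step 3 is the third risk: the free C9 alkoxide, possible over-addition, and the pivalaldehyde released near excess acetylide. The fallback sets out from 6 and changes the acyl donor. Aminolysis of 6 (MeNHOMe·HCl, AlMe3, CH2Cl2, 0 °C to rt) opens the dioxolanone with loss of pivalaldehyde to (2S,3R)-2,3-dihydroxy-N,4,4-trimethoxy-N,2-dimethylbutanamide F4. Addition of acetylide 8 (4.5 equiv, THF, −78 to −20 °C) to this Weinreb amide stops cleanly at the ketone, coming back to the route at 10.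

**Further compounds**
F1 | step 9 | methyl (2E)-3-[(4S)-2,2-dimethyl-1,3-dioxolan-4-yl]-2-[(4,4,5,5-tetramethyl-1,3,2-dioxaborolan-2-yl)methyl]prop-2-enoate | COC(=O)/C(CB1OC(C)(C)C(C)(C)O1)=C/[C@H]2COC(C)(C)O2
F2 | step 14 | (1S,2S)-2-(acetyloxy)-1-[(2R,3S)-4-[(dimethylamino)methyl]-2-ethenyl-5-oxooxolan-3-yl]-2-[(2S)-2-methyl-3-oxo-5-(prop-1-en-2-yl)-2,3-dihydrofuran-2-yl]ethyl 2-methylprop-2-enoate | C=C(C)C1=CC(=O)[C@@](C)(O1)[C@@H](OC(C)=O)[C@@H](OC(=O)C(C)=C)[C@H]2C(CN(C)C)C(=O)O[C@@H]2C=C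
F3 | step 14 | (4Z,6R,7S,8S,9S,10S)-9-acetoxy-13-(dimethylamino)-8-(methacryloyloxy)-1-oxo-3,10-epoxygermacra-2,4-dien-12,6-olide | C=C(C)C(=O)O[C@H]1[C@H]2C(CN(C)C)C(=O)O[C@@H]2/C=C(/C)C2=CC(=O)[C@@](C)(O2)[C@H]1OC(C)=O
F4 | step 3 | (2S,3R)-2,3-dihydroxy-N,4,4-trimethoxy-N,2-dimethylbutanamide | CON(C)C(=O)[C@@](C)(O)[C@@H](O)C(OC)OC
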